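**Plan**
1. Retrosynthesis: the three phenols are masked as MOM ethers; the C2–H/C3–H pair is removed to give the flavone; ring C is then cut in one stroke at C4a–C4, C4–C3 and O1–C2; the two aryl–prenyl bonds, the C4a–I bond and the aryl–alkyne bond go back to aryl-metal chemistry.
2. Enabling feature: ring C is only the chain C2–C3–C4 slung between O1 (on C8a) and C4a of ring A. C4 is a lone carbonyl carbon and can be CO itself, C2–C3 is the ethynyl group of the ring-B arene, and ring A supplies a free O1–H next to an iodine on C4a.
3. Forward: ring A (from a symmetric triphenol, five steps) and ring B (from a brominated guaiacol, four steps) are made separately with their prenyl groups in place; ring C is closed last, at the flavone level, by palladium-catalysed union of iodophenol, CO and alkyne.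
4. Stereochemistry: C2 is the only stereocentre. It is set after ring closure by ligand-controlled copper hydride conjugate reduction of the flavone C2=C3 bond; acid then removes the MOM groups.

Key step: step 10

Assumption: (S)-DTBM-SEGPHOS is taken as the ligand enantiomer whose copper hydride attacks the face of C2 that leads to the (2S)-flavanone; should the sense be the reverse, the (R)-ligand is used with no other change.

**Route**

Step 1
Reactants: 1 phloroglucinol
Product: 2 3,5-bis(methoxymethoxy)phenol
Conditions: MOMCl (2.0 equiv), i-Pr2NEt (2.4 equiv), DMF, 0 °C to rt; chromatography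
Reagents that add atoms: chloromethyl methyl ether (MOMCl), COCCl
Why: Williamson-type O-alkylation with the chloromethyl ether; because the triphenol is threefold symmetric, the bis-ether is a single regioisomer and only has to be separated from the mono- and tris-ethers of the statistical mixture.

Step 2
Reactants: 2 3,5-bis(methoxymethoxy)phenol
Product: 3 3,5-bis(methoxymethoxy)phenyl N,N-diethylcarbamate
Conditions: ClC(O)NEt2, K2CO3, MeCN, reflux
Reagents that add atoms: N,N-diethylcarbamoyl chloride, CCN(CC)C(Cl)=O
Why: O-carbamoylation of the phenoxide (acyl substitution) puts the strongest oxygen-based director for ortho-metalation on the one oxygen that becomes O1 and so distinguishes it from the two MOM-protected oxygens.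

Step 3
Reactants: 3 3,5-bis(methoxymethoxy)phenyl N,N-diethylcarbamate; 4 prenyl bromide
Product: 6 3,5-bis(methoxymethoxy)-2-(3-methylbut-2-enyl)phenyl N,N-diethylcarbamate, via ortho-lithiated carbamate 5 (not isolated)
Conditions: s-BuLi, TMEDA, THF, −78 °C; then prenyl bromide, CuBr·SMe2 (10 mol %), −78 to −40 °C
Reagents that add atoms: prenyl bromide, CC(C)=CCBr
Why: Directed ortho-metalation followed by copper-catalysed allylation: the carbamate carbonyl binds s-BuLi·TMEDA and steers deprotonation to one of the two equivalent C–H bonds between carbamate and MOM ether (the stronger director outweighs the single site between the two MOM ethers), and the aryllithium is alkylated at the primary carbon of prenyl bromide (SN2) while the temperature stays below that of the anionic Fries rearrangement.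

Step 4
Reactants: 6 3,5-bis(methoxymethoxy)-2-(3-methylbut-2-enyl)phenyl N,N-diethylcarbamate
Product: 8 2-iodo-3,5-bis(methoxymethoxy)-6-(3-methylbut-2-enyl)phenyl N,N-diethylcarbamate, via aryllithium 7 (not isolated)
Conditions: s-BuLi, TMEDA, THF, −78 °C; then I2, THF, −78 °C; aq. Na2S2O3
Reagents that add atoms: iodine, II
Why: Second directed ortho-metalation and iodinolysis: the complexed base removes the only ring proton left ortho to the carbamate (ring deprotonation being kinetically preferred over lateral deprotonation of the prenyl CH2 with s-BuLi·TMEDA at −78 °C) and iodine quenches the aryllithium faster than it can add to the trisubstituted alkene, placing the halogen on the future C4a.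

Step 5
Reactants: 8 2-iodo-3,5-bis(methoxymethoxy)-6-(3-methylbut-2-enyl)phenyl N,N-diethylcarbamate
Product: 9 2-iodo-3,5-bis(methoxymethoxy)-6-(3-methylbut-2-enyl)phenol
Conditions: KOH, EtOH/H2O, reflux; then aq. NH4Cl
Reagents that add atoms: none
Why: Alkaline hydrolysis of the aryl carbamate (acyl substitution at the carbamoyl carbon with phenoxide as leaving group) frees O1, and hydroxide leaves the MOM acetals, the aryl iodide and the prenyl alkene untouched.

Step 6
Reactants: 10 4-bromo-2-methoxyphenol
Product: 11 4-bromo-2-methoxy-1-(methoxymethoxy)benzene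
Conditions: MOMCl, i-Pr2NEt, CH2Cl2, 0 °C to rt
Reagents that add atoms: chloromethyl methyl ether (MOMCl), COCCl
Why: Williamson-type O-alkylation of the single phenol gives the MOM ether, which tolerates the lithium amide, palladium and amine conditions that follow and is removed together with the other MOM groups at the end.

Step 7
Reactants: 11 4-bromo-2-methoxy-1-(methoxymethoxy)benzene; 4 prenyl bromide
Product: 13 1-bromo-3-methoxy-4-(methoxymethoxy)-2-(3-methylbut-2-enyl)benzene, via ortho-bromoaryllithium 12 (not isolated)
Conditions: LiN(i-Pr)2, THF, −78 °C; then prenyl bromide, CuBr·SMe2 (10 mol %), −78 °C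
Reagents that add atoms: prenyl bromide, CC(C)=CCBr
Why: Deprotonative lithiation and allylation: the lithium amide, which cannot exchange with bromine, removes the most acidic ring proton, the one flanked by bromine and the methoxy group, and the ortho-bromoaryllithium, held at −78 °C so that LiBr is not lost to an aryne, is alkylated at the primary carbon of prenyl bromide under copper catalysis.

Step 8
Reactants: 13 1-bromo-3-methoxy-4-(methoxymethoxy)-2-(3-methylbut-2-enyl)benzene; 14 trimethylsilylacetylene
Product: 15 {[3-methoxy-4-(methoxymethoxy)-2-(3-methylbut-2-enyl)phenyl]ethynyl}trimethylsilane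
Conditions: PdCl2(PhCN)2 (3 mol %), [HP(t-Bu)3]BF4 (6 mol %), CuI (2 mol %), i-Pr2NH, 1,4-dioxane, rt to 40 °C
Reagents that add atoms: trimethylsilylacetylene, C#C[Si](C)(C)C
Why: Sonogashira coupling: the bulky electron-rich phosphine lets zerovalent palladium insert into the electron-rich, ortho-substituted C–Br bond near room temperature, and the silyl cap prevents double arylation of acetylene.

Step 9
Reactants: 15 {[3-methoxy-4-(methoxymethoxy)-2-(3-methylbut-2-enyl)phenyl]ethynyl}trimethylsilane
Product: 16 1-ethynyl-3-methoxy-4-(methoxymethoxy)-2-(3-methylbut-2-enyl)benzene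
Conditions: K2CO3 (cat.), MeOH, rt
Reagents that add atoms: none
Why: Base-catalysed methanolysis of the alkynyl C–Si bond (protodesilylation) releases the terminal alkyne without affecting the MOM ethers or the prenyl group.

Step 10
Reactants: 9 2-iodo-3,5-bis(methoxymethoxy)-6-(3-methylbut-2-enyl)phenol; 16 1-ethynyl-3-methoxy-4-(methoxymethoxy)-2-(3-methylbut-2-enyl)benzene; 17 carbon monoxide
Product: 20 2-[3-methoxy-4-(methoxymethoxy)-2-(3-methylbut-2-enyl)phenyl]-5,7-bis(methoxymethoxy)-8-(3-methylbut-2-enyl)-4H-chromen-4-one, via ortho-hydroxyaryl ynone 18 (not isolated), via enaminone 19 (not isolated)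
Conditions: PdCl2(PPh3)2 (5 mol %), CO (20 bar), Et2NH, 120 °C, autoclave
Reagents that add atoms: carbon monoxide, [C-]#[O+]
Why: Zerovalent palladium, formed from PdCl2(PPh3)2 in the amine under CO, inserts into the C4a–I bond of 9, CO inserts to give the aroylpalladium species, and the amine-generated acetylide of 16 is transferred and reductively eliminated to ynone 18, which forms C4a–C4 and C4–C3. Et2NH then adds to the ynone to give enaminone 19, and the free O1–H attacks C2 with loss of the amine, which forms O1–C2 and closes ring C by a 6-endo-trig addition–elimination (overall the 6-endo mode on the ynone) to the 4-pyranone. The closest known reaction type is the palladium-catalysed carbonylative Sonogashira annulation of ortho-iodophenols with terminal alkynes to flavones in secondary amines. No stereocentre is created. The step needs carbonylation ahead of direct alkyne coupling (which would lead to a benzofuran) and 6-endo rather than 5-exo closure (which would lead to an aurone); CO pressure secures the first and the secondary amine, by routing closure through the enaminone, secures the second, while the ring fusion is fixed by the substrate because the only free hydroxyl ortho to iodine is O1, the other ortho oxygen being MOM-capped, so the prenyl group must end at C8. Oxidative addition at the doubly ortho-substituted, electron-rich iodide is expected to be the slow step, hence 120 °C and 20 bar.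

Step 11
Reactants: 20 2-[3-methoxy-4-(methoxymethoxy)-2-(3-methylbut-2-enyl)phenyl]-5,7-bis(methoxymethoxy)-8-(3-methylbut-2-enyl)-4H-chromen-4-one
Product: 22 (2S)-2-[3-methoxy-4-(methoxymethoxy)-2-(3-methylbut-2-enyl)phenyl]-5,7-bis(methoxymethoxy)-8-(3-methylbut-2-enyl)chroman-4-one, via silyl enol ether 21 (not isolated)
Conditions: Cu(OAc)2 (5 mol %), (S)-DTBM-SEGPHOS (5.5 mol %), (EtO)2MeSiH (3 equiv), toluene, 0 °C to rt; then 1 M HCl (aq), THF, 0 °C
Reagents that add atoms: none
Why: Copper hydride asymmetric conjugate reduction (1,4-hydrosilylation): the DTBM-SEGPHOS-bound Cu–H adds hydride to C2 of the chromone from the face left open by the chiral ligand, which sets C2 as S, the copper enolate is silylated to enol ether 21, which is protected from ketone reduction and from ring opening until mild acid releases the ketone, and isolated trisubstituted alkenes and MOM ethers do not react with copper hydride.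

Step 12
Reactants: 22 (2S)-2-[3-methoxy-4-(methoxymethoxy)-2-(3-methylbut-2-enyl)phenyl]-5,7-bis(methoxymethoxy)-8-(3-methylbut-2-enyl)chroman-4-one
Product: 23 (2S)-5,7-dihydroxy-2-[4-hydroxy-3-methoxy-2-(3-methylbut-2-enyl)phenyl]-8-(3-methylbut-2-enyl)chroman-4-one
Conditions: 3 M HCl (aq), MeOH, 40 °C
Reagents that add atoms: none
Why: Acid-catalysed acetal exchange with methanol removes the three MOM groups; conditions are kept mild and short so that neither the 7-OH adds to the 8-prenyl alkene (chroman formation) nor C2 epimerises by ring opening, and no bond to C2 is broken.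

**Compound list**
1 | phloroglucinol | Oc1cc(O)cc(O)c1 | starting material
2 | 3,5-bis(methoxymethoxy)phenol | COCOc1cc(O)cc(OCOC)c1 | intermediate
3 | 3,5-bis(methoxymethoxy)phenyl N,N-diethylcarbamate | CCN(CC)C(=O)Oc1cc(OCOC)cc(OCOC)c1 | intermediate
4 | prenyl bromide (1-bromo-3-methylbut-2-ene) | CC(C)=CCBr | starting material
5 | [2-(diethylcarbamoyloxy)-4,6-bis(methoxymethoxy)phenyl]lithium (not isolated) | CCN(CC)C(=O)Oc1cc(OCOC)cc(OCOC)c1[Li] | intermediate
6 | 3,5-bis(methoxymethoxy)-2-(3-methylbut-2-enyl)phenyl N,N-diethylcarbamate | CCN(CC)C(=O)Oc1cc(OCOC)cc(OCOC)c1CC=C(C)C | intermediate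
7 | [2-(diethylcarbamoyloxy)-4,6-bis(methoxymethoxy)-3-(3-methylbut-2-enyl)phenyl]lithium (not isolated) | CCN(CC)C(=O)Oc1c([Li])c(OCOC)cc(OCOC)c1CC=C(C)C | intermediate
8 | 2-iodo-3,5-bis(methoxymethoxy)-6-(3-methylbut-2-enyl)phenyl N,N-diethylcarbamate | CCN(CC)C(=O)Oc1c(I)c(OCOC)cc(OCOC)c1CC=C(C)C | intermediate
9 | 2-iodo-3,5-bis(methoxymethoxy)-6-(3-methylbut-2-enyl)phenol | Oc1c(I)c(OCOC)cc(OCOC)c1CC=C(C)C | intermediate
10 | 4-bromo-2-methoxyphenol | COc1cc(Br)ccc1O | starting material
11 | 4-bromo-2-methoxy-1-(methoxymethoxy)benzene | COCOc1ccc(Br)cc1OC | intermediate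
12 | [6-bromo-2-methoxy-3-(methoxymethoxy)phenyl]lithium (not isolated) | COCOc1ccc(Br)c([Li])c1OC | intermediate
13 | 1-bromo-3-methoxy-4-(methoxymethoxy)-2-(3-methylbut-2-enyl)benzene | COCOc1ccc(Br)c(CC=C(C)C)c1OC | intermediate
14 | trimethylsilylacetylene | C#C[Si](C)(C)C | starting material
15 | {[3-methoxy-4-(methoxymethoxy)-2-(3-methylbut-2-enyl)phenyl]ethynyl}trimethylsilane | COCOc1ccc(C#C[Si](C)(C)C)c(CC=C(C)C)c1OC | intermediate
16 | 1-ethynyl-3-methoxy-4-(methoxymethoxy)-2-(3-methylbut-2-enyl)benzene | COCOc1ccc(C#C)c(CC=C(C)C)c1OC | intermediate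
17 | carbon monoxide | [C-]#[O+] | starting material
18 | 1-[2-hydroxy-4,6-bis(methoxymethoxy)-3-(3-methylbut-2-enyl)phenyl]-3-[3-methoxy-4-(methoxymethoxy)-2-(3-methylbut-2-enyl)phenyl]prop-2-yn-1-one (not isolated) | Oc1c(C(=O)C#Cc2ccc(OCOC)c(OC)c2CC=C(C)C)c(OCOC)cc(OCOC)c1CC=C(C)C | intermediate
19 | 3-(diethylamino)-1-[2-hydroxy-4,6-bis(methoxymethoxy)-3-(3-methylbut-2-enyl)phenyl]-3-[3-methoxy-4-(methoxymethoxy)-2-(3-methylbut-2-enyl)phenyl]prop-2-en-1-one (not isolated; alkene geometry not fixed) | Oc1c(C(=O)C=C(N(CC)CC)c2ccc(OCOC)c(OC)c2CC=C(C)C)c(OCOC)cc(OCOC)c1CC=C(C)C | intermediate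
20 | 2-[3-methoxy-4-(methoxymethoxy)-2-(3-methylbut-2-enyl)phenyl]-5,7-bis(methoxymethoxy)-8-(3-methylbut-2-enyl)-4H-chromen-4-one | COc1c(OCOC)ccc(-c2cc(=O)c3c(OCOC)cc(OCOC)c(CC=C(C)C)c3o2)c1CC=C(C)C | intermediate
21 | (2S)-4-{[diethoxy(methyl)silyl]oxy}-2-[3-methoxy-4-(methoxymethoxy)-2-(3-methylbut-2-enyl)phenyl]-5,7-bis(methoxymethoxy)-8-(3-methylbut-2-enyl)-2H-chromene (not isolated) | COc1c(OCOC)ccc([C@@H]2C=C(O[Si](C)(OCC)OCC)c3c(OCOC)cc(OCOC)c(CC=C(C)C)c3O2)c1CC=C(C)C | intermediate
22 | (2S)-2-[3-methoxy-4-(methoxymethoxy)-2-(3-methylbut-2-enyl)phenyl]-5,7-bis(methoxymethoxy)-8-(3-methylbut-2-enyl)chroman-4-one | COc1c(OCOC)ccc([C@@H]2CC(=O)c3c(OCOC)cc(OCOC)c(CC=C(C)C)c3O2)c1CC=C(C)C | intermediate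
23 | (2S)-5,7-dihydroxy-2-[4-hydroxy-3-methoxy-2-(3-methylbut-2-enyl)phenyl]-8-(3-methylbut-2-enyl)chroman-4-one | COc1c(O)ccc([C@@H]2CC(=O)c3c(O)cc(O)c(CC=C(C)C)c3O2)c1CC=C(C)C | target

**Totals**
Total step count: 12.
Longest linear sequence: 8 steps (steps 1–5, then 10–12); the ring-B branch (steps 6–9) joins at step 10.

**Steps most likely to fail**

1. Step 11. Hydride transfer may be slow, because the chromone is a vinylogous ester flanked by the 5-OMOM group and by a twisted, ortho-prenylated ring B. The catalyst may also discriminate the two faces of C2 poorly, and base-mediated ring opening and reclosure of the product would erode enantiomeric purity further. Fallback (resolution in place of catalyst control): setting out from 20, the less encumbered achiral copper hydride made from Cu(OAc)2, 1,2-bis(diphenylphosphino)benzene and (EtO)2MeSiH should give the racemic silyl enol ether F1, which is hydrolysed as in step 11 to the racemic tri-O-MOM flavanone F2. Preparative chromatography on a polysaccharide chiral stationary phase should then separate F2 into 22, at which the route is rejoined, and the (2R)-tri-O-MOM flavanone F3, which is set aside.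

2. Step 10. Oxidative addition to the hindered, electron-rich iodide may be so slow that alkyne homocoupling, aminocarbonylation of the aroylpalladium species by Et2NH, or CO-free coupling towards a benzofuran take over. Fallback (the same ynone by polar acylation, without palladium): setting out from 16, n-BuLi in THF at −78 °C gives the lithium acetylide F4, which is acylated with N-methoxy-N-methylcarbamoyl chloride to the N-methoxy-N-methyl ynamide F5. Setting out from 9, n-BuLi (2.1 equiv, THF, −78 °C) removes the phenolic proton and exchanges iodine for lithium to give the O,C-dilithio species F6, whose aryl carbanion adds once to F5. Aqueous NH4Cl work-up should give ynone 18, at which the route is rejoined; Et2NH in EtOH at 40 °C then closes it through 19 to 20.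

3. Step 4. Deprotonation may stray to the ring C–H between the two MOM ethers or to the benzylic–allylic CH2 of the prenyl group, which would place iodine on the wrong carbon or degrade the side chain. Fallback (electrophilic substitution instead of deprotonation): setting out from 6, N-iodosuccinimide with catalytic CF3CO2H in MeCN at 0 °C should iodinate the ring directly. With O1 held as the weakly donating carbamate, the C–H next to it is para to one MOM ether and ortho to the other, whereas the competing C–H is only ortho to two MOM ethers. Substitution is therefore expected at the future C4a and gives 8, at which the route is rejoined; this fallback makes no new compound (F0).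

**Further compounds**
F1 | step 11 | racemic 4-{[diethoxy(methyl)silyl]oxy}-2-[3-methoxy-4-(methoxymethoxy)-2-(3-methylbut-2-enyl)phenyl]-5,7-bis(methoxymethoxy)-8-(3-methylbut-2-enyl)-2H-chromene | COc1c(OCOC)ccc(C2C=C(O[Si](C)(OCC)OCC)c3c(OCOC)cc(OCOC)c(CC=C(C)C)c3O2)c1CC=C(C)C
F2 | step 11 | racemic 2-[3-methoxy-4-(methoxymethoxy)-2-(3-methylbut-2-enyl)phenyl]-5,7-bis(methoxymethoxy)-8-(3-methylbut-2-enyl)chroman-4-one | COc1c(OCOC)ccc(C2CC(=O)c3c(OCOC)cc(OCOC)c(CC=C(C)C)c3O2)c1CC=C(C)C
F3 | step 11 | (2R)-2-[3-methoxy-4-(methoxymethoxy)-2-(3-methylbut-2-enyl)phenyl]-5,7-bis(methoxymethoxy)-8-(3-methylbut-2-enyl)chroman-4-one | COc1c(OCOC)ccc([C@H]2CC(=O)c3c(OCOC)cc(OCOC)c(CC=C(C)C)c3O2)c1CC=C(C)C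
F4 | step 10 | {[3-methoxy-4-(methoxymethoxy)-2-(3-methylbut-2-enyl)phenyl]ethynyl}lithium | [Li]C#Cc1ccc(OCOC)c(OC)c1CC=C(C)C
F5 | step 10 | N-methoxy-N-methyl-3-[3-methoxy-4-(methoxymethoxy)-2-(3-methylbut-2-enyl)phenyl]prop-2-ynamide | CON(C)C(=O)C#Cc1ccc(OCOC)c(OC)c1CC=C(C)C
F6 | step 10 | lithium 2-lithio-3,5-bis(methoxymethoxy)-6-(3-methylbut-2-enyl)phenoxide | [Li]Oc1c([Li])c(OCOC)cc(OCOC)c1CC=C(C)C
F0 | step 4 | none | none
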